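**Plan**
1. Cuts: the two aldehydes go back to the 11,12-diol and the C1–O acyl bond to p-coumaric acid. Ring B is cut at C10–C9 and C7–C8, a Diels–Alder disconnection once C7=C8 is moved to C8=C9 and C5=C6 is added. The C5–C6 bond is cut back to a vinylogous ester from 2-methylcyclohexane-1,3-dione.
2. Enabling feature: ring B (C5–C10) is a cyclohexene whose adjacent carbons C8 and C9 carry the one-carbon carbonyl groups C12 and C11, the imprint of an acetylenedicarboxylate. C10=C5 with C6=C7 is a 1-vinylcyclohexene diene on ring A, and the C1 oxygen is allylic to the diene terminus C10.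
3. Forward order: ring A is elaborated first (gem-dimethylation, vinyl addition with carbonyl transposition, reduction at C1). Ring B is closed last by cycloaddition with dimethyl acetylenedicarboxylate, which also brings in C11 and C12 and creates the quaternary C10.
4. Stereochemistry: C1 from a Corey–Bakshi–Shibata reduction; C10 by addition anti to the pseudoaxial C1 ester; C9 by α-face protonation and C5 by α-face hydrogenation, both steered by the C10 methyl; the (E)-alkene comes with p-coumaric acid.
5. End game: hydride reduction to the triol, silylation of the two primary hydroxyls, esterification at O1, desilylation, double Swern oxidation, release of the phenol.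

Key step: step 6

Remark: drimane numbering is used (ring A = C1–C5, C10; ring B = C5–C10; C11 on C9, C12 on C8; β is the face of the C10 methyl). The target SMILES is read as 1R with the C1 oxygen, the C10 methyl and the C9 formyl group β and H5 α.

**Step 1**
Reactants: 1 2-methylcyclohexane-1,3-dione
Product: 2 3-ethoxy-2-methylcyclohex-2-en-1-one
Conditions: EtOH, TsOH·H2O (cat.), toluene, reflux, Dean–Stark
Reagents that add atoms: ethanol, CCO
Why: Acid-catalysed enol etherification of a symmetric cyclic 1,3-dione with azeotropic removal of water should give the vinylogous ester without any regiochemical question and without a stereocentre.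

**Step 2**
Reactants: 2 3-ethoxy-2-methylcyclohex-2-en-1-one
Product: 4 3-ethoxy-2,6,6-trimethylcyclohex-2-en-1-one, via 6-monomethyl vinylogous ester 3 (not isolated)
Conditions: LiN(iPr)2, THF, −78 °C, then MeI; second portion of LiN(iPr)2, −78 °C, then MeI, −78 °C to rt (one pot)
Reagents that add atoms: iodomethane, CI
Why: Kinetic deprotonation of a vinylogous ester occurs at the alpha-prime carbon, so two successive enolate alkylations (Stork–Danheiser alkylation) should place the gem-dimethyl group next to the carbonyl, and the stereocentre of 3 vanishes in the second methylation.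

**Step 3**
Reactants: 4 3-ethoxy-2,6,6-trimethylcyclohex-2-en-1-one
Product: 6 2,4,4-trimethyl-3-vinylcyclohex-2-en-1-one, via tertiary allylic alcohol 5 (not isolated)
Conditions: CH2=CHMgBr, anhydrous CeCl3, THF, −78 to 0 °C; then 1 M aq. HCl, rt
Reagents that add atoms: vinylmagnesium bromide, C=C[Mg]Br; water, O
Why: 1,2-Addition of the CeCl3-modified Grignard reagent to the hindered carbonyl, then acid hydrolysis of the enol ether with loss of the tertiary hydroxyl (Stork–Danheiser 1,3-carbonyl transposition), should give the dienone, in which no stereocentre remains.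

**Step 4**
Reactants: 6 2,4,4-trimethyl-3-vinylcyclohex-2-en-1-one
Product: 7 (R)-2,4,4-trimethyl-3-vinylcyclohex-2-en-1-ol
Conditions: (S)-2-methyl-CBS-oxazaborolidine (20 mol %), catecholborane, toluene, −78 °C; aq. NaOH work-up
Reagents that add atoms: none
Why: In this Corey–Bakshi–Shibata reduction the fully substituted alkenyl side acts as the large group and the ring CH2 as the small one, so the (S)-catalyst should deliver hydride to the face that gives the (R)-carbinol (the future C1), while catecholborane at low temperature leaves the diene untouched.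

**Step 5**
Reactants: 7 (R)-2,4,4-trimethyl-3-vinylcyclohex-2-en-1-ol
Product: 8 (R)-2,4,4-trimethyl-3-vinylcyclohex-2-en-1-yl pivalate
Conditions: PivCl, pyridine, DMAP (cat.), CH2Cl2, 0 °C to rt
Reagents that add atoms: pivaloyl chloride, CC(C)(C)C(=O)Cl
Why: DMAP-catalysed acylation at oxygen leaves the carbinol centre untouched and installs a bulky, heat-stable ester that will screen one diene face and is later cleaved by the same hydride that reduces the methyl esters.

**Step 6**
Reactants: 8 (R)-2,4,4-trimethyl-3-vinylcyclohex-2-en-1-yl pivalate; 9 dimethyl acetylenedicarboxylate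
Product: 10 dimethyl 1β-(pivaloyloxy)drima-5,8-diene-11,12-dioate
Conditions: 9 (3 equiv), BHT (cat.), toluene, 110 °C, sealed tube
Reagents that add atoms: none
Why: A thermal, concerted, suprafacial [4+2] cycloaddition between the s-cis diene C10=C5–C6=C7 on ring A and the alkyne should form the C10–C9 and C7–C8 bonds at once and leave C5=C6 and C8=C9. The closest known reaction type is the Diels–Alder reaction of 2,6,6-trimethyl-1-vinylcyclohexene-type semicyclic dienes with acetylenedicarboxylates, here with an added allylic ester. Ring B is closed as the only new ring by intermolecular [4+2] annulation onto the existing ring A, giving a cyclohexa-1,4-diene that cannot aromatise because C10 is quaternary. The single new stereocentre, C10, is controlled by C1: allylic 1,2-strain with the C10 methyl holds the pivaloyloxy group pseudoaxial, so the dienophile should bond to C10 on the opposite face, which places C9 trans and the methyl cis to the C1 oxygen, as in the target. The step needs only π-facial selectivity, since the symmetric dienophile removes the regiochemical question and a linear alkyne has no endo/exo issue; the bulky ester secures the face and the doubly ester-activated alkyne secures reaction at the hindered terminus.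

**Step 7**
Reactants: 10 dimethyl 1β-(pivaloyloxy)drima-5,8-diene-11,12-dioate
Product: 11 dimethyl 1β-(pivaloyloxy)-9αH-drima-5,7-diene-11,12-dioate
Conditions: DBU, THF, rt
Reagents that add atoms: none
Why: Base-mediated 1,3-prototropic isomerisation through the C7-deprotonated extended enolate should give the conjugated 5,7-dienoate, with reprotonation at C9 from the α-face, opposite the C10 methyl and the C1 ester, setting the 9β-ester (9αH).

**Step 8**
Reactants: 11 dimethyl 1β-(pivaloyloxy)-9αH-drima-5,7-diene-11,12-dioate
Product: 12 dimethyl 1β-(pivaloyloxy)drim-7-ene-11,12-dioate (5αH, 9αH)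
Conditions: H2 (1 atm), 10% Pd/C, EtOAc, rt
Reagents that add atoms: none
Why: Heterogeneous hydrogenation should saturate the distal double bond C5=C6 of the dienoate from the α-face, because the β-face is screened by the axial C10 methyl and the C1 ester, which sets 5αH (trans ring fusion) and leaves the ester-bearing C7=C8 bond in place.

**Step 9**
Reactants: 12 dimethyl 1β-(pivaloyloxy)drim-7-ene-11,12-dioate
Product: 13 drim-7-ene-1β,11,12-triol
Conditions: LiAlH4, Et2O, 0 °C to rt
Reagents that add atoms: none
Why: Hydride reduction of esters to alcohols should convert both methyl esters (the enoate by 1,2-reduction to the allylic alcohol) and cleave the pivalate in one operation without touching a stereocentre.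

**Step 10**
Reactants: 13 drim-7-ene-1β,11,12-triol
Product: 14 11,12-bis(triethylsilyloxy)drim-7-en-1β-ol
Conditions: TESCl (2.2 equiv), imidazole, CH2Cl2, −20 °C
Reagents that add atoms: chlorotriethylsilane, CC[Si](Cl)(CC)CC
Why: Chemoselective silylation should take the two primary hydroxyls and leave free the secondary C1 hydroxyl, which is neopentyl-like next to the quaternary C10 and reacts far more slowly.

**Step 11**
Reactants: 15 (E)-p-coumaric acid
Product: 17 (E)-4-(tert-butyldimethylsilyloxy)cinnamic acid, via bis-silylated coumarate 16 (not isolated)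
Conditions: TBSCl (2.5 equiv), imidazole, DMF, rt; then AcOH–THF–H2O, rt
Reagents that add atoms: tert-butyldimethylsilyl chloride, CC(C)(C)[Si](C)(C)Cl
Why: Exhaustive silylation followed by selective hydrolysis of the labile silyl ester should leave the aryl silyl ether, which is stable to mild acid, and the (E)-alkene is not involved.

**Step 12**
Reactants: 14 11,12-bis(triethylsilyloxy)drim-7-en-1β-ol; 17 (E)-4-(tert-butyldimethylsilyloxy)cinnamic acid
Product: 19 11,12-bis(triethylsilyloxy)drim-7-en-1β-yl (E)-4-(tert-butyldimethylsilyloxy)cinnamate, via mixed carboxylic anhydride 18 (not isolated)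
Conditions: 2,4,6-Cl3C6H2COCl, Et3N, THF, rt; then 14, DMAP, toluene, 60 °C
Reagents that add atoms: none
Why: In this Yamaguchi esterification DMAP attacks the mixed anhydride at the cinnamoyl carbonyl and the acylpyridinium formed should be reactive enough to acylate the hindered C1 hydroxyl at oxygen, so the C1 configuration and the (E)-alkene are retained.

**Step 13**
Reactants: 19 11,12-bis(triethylsilyloxy)drim-7-en-1β-yl (E)-4-(tert-butyldimethylsilyloxy)cinnamate
Product: 20 11,12-dihydroxydrim-7-en-1β-yl (E)-4-(tert-butyldimethylsilyloxy)cinnamate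
Conditions: PPTS (cat.), MeOH–CH2Cl2, 0 °C
Reagents that add atoms: none
Why: Acid-catalysed methanolysis should remove the primary triethylsilyl ethers while the aryl silyl ether and the cinnamate survive, and a cold, short reaction limits acyl migration from O1 to O11.

**Step 14**
Reactants: 20 11,12-dihydroxydrim-7-en-1β-yl (E)-4-(tert-butyldimethylsilyloxy)cinnamate
Product: 21 1β-[(E)-4-(tert-butyldimethylsilyloxy)cinnamoyloxy]drim-7-ene-11,12-dial
Conditions: (COCl)2, DMSO, CH2Cl2, −78 °C; then Et3N, −78 to −30 °C; cold pH 7 buffer quench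
Reagents that add atoms: none
Why: Swern oxidation activates both hydroxyls as alkoxysulfonium ions before the base is added, which should give the 1,4-dialdehyde without lactol or lactone formation, and the low temperature with a buffered quench protects the base-labile 9β-formyl centre.

**Step 15**
Reactants: 21 1β-[(E)-4-(tert-butyldimethylsilyloxy)cinnamoyloxy]drim-7-ene-11,12-dial
Product: 22 1β-[(E)-4-hydroxycinnamoyloxy]drim-7-ene-11,12-dial (CNP0187624.1)
Conditions: HF·pyridine, pyridine, THF, 0 °C
Reagents that add atoms: none
Why: Fluoride cleavage of the aryl silyl ether under mildly acidic buffered conditions should free the phenol without base-induced epimerisation at C9 or cleavage of the ester.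

**Compound list**
1 | 2-methylcyclohexane-1,3-dione | CC1C(=O)CCCC1=O | starting material
2 | 3-ethoxy-2-methylcyclohex-2-en-1-one | CCOC1=C(C)C(=O)CCC1 | intermediate
3 | 3-ethoxy-2,6-dimethylcyclohex-2-en-1-one (racemic, not isolated) | CCOC1=C(C)C(=O)C(C)CC1 | intermediate
4 | 3-ethoxy-2,6,6-trimethylcyclohex-2-en-1-one | CCOC1=C(C)C(=O)C(C)(C)CC1 | intermediate
5 | 3-ethoxy-2,6,6-trimethyl-1-vinylcyclohex-2-en-1-ol (racemic, formed as its magnesium alkoxide, not isolated) | CCOC1=C(C)C(O)(C=C)C(C)(C)CC1 | intermediate
6 | 2,4,4-trimethyl-3-vinylcyclohex-2-en-1-one | C=CC1=C(C)C(=O)CCC1(C)C | intermediate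
7 | (R)-2,4,4-trimethyl-3-vinylcyclohex-2-en-1-ol | CC1(C)CC[C@@H](O)C(C)=C1C=C | intermediate
8 | (R)-2,4,4-trimethyl-3-vinylcyclohex-2-en-1-yl pivalate | CC1(C)CC[C@@H](OC(=O)C(C)(C)C)C(C)=C1C=C | intermediate
9 | dimethyl acetylenedicarboxylate | COC(=O)C#CC(=O)OC | starting material
10 | dimethyl 1β-(pivaloyloxy)drima-5,8-diene-11,12-dioate | CC1(C)CC[C@@H](OC(=O)C(C)(C)C)[C@]2(C)C(C(=O)OC)=C(C(=O)OC)CC=C12 | intermediate
11 | dimethyl 1β-(pivaloyloxy)-9αH-drima-5,7-diene-11,12-dioate | CC1(C)CC[C@@H](OC(=O)C(C)(C)C)[C@]2(C)[C@@H](C(=O)OC)C(C(=O)OC)=CC=C12 | intermediate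
12 | dimethyl 1β-(pivaloyloxy)drim-7-ene-11,12-dioate (5αH, 9αH) | CC1(C)CC[C@@H](OC(=O)C(C)(C)C)[C@]2(C)[C@@H](C(=O)OC)C(C(=O)OC)=CC[C@@H]12 | intermediate
13 | drim-7-ene-1β,11,12-triol | CC1(C)CC[C@@H](O)[C@]2(C)[C@@H](CO)C(CO)=CC[C@@H]12 | intermediate
14 | 11,12-bis(triethylsilyloxy)drim-7-en-1β-ol | CC1(C)CC[C@@H](O)[C@]2(C)[C@@H](CO[Si](CC)(CC)CC)C(CO[Si](CC)(CC)CC)=CC[C@@H]12 | intermediate
15 | (E)-p-coumaric acid | OC(=O)/C=C/c1ccc(O)cc1 | starting material
16 | tert-butyldimethylsilyl (E)-4-(tert-butyldimethylsilyloxy)cinnamate (not isolated) | CC(C)(C)[Si](C)(C)OC(=O)/C=C/c1ccc(O[Si](C)(C)C(C)(C)C)cc1 | intermediate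
17 | (E)-4-(tert-butyldimethylsilyloxy)cinnamic acid | CC(C)(C)[Si](C)(C)Oc1ccc(/C=C/C(=O)O)cc1 | intermediate
18 | (E)-4-(tert-butyldimethylsilyloxy)cinnamic 2,4,6-trichlorobenzoic anhydride (not isolated) | CC(C)(C)[Si](C)(C)Oc1ccc(/C=C/C(=O)OC(=O)c2c(Cl)cc(Cl)cc2Cl)cc1 | intermediate
19 | 11,12-bis(triethylsilyloxy)drim-7-en-1β-yl (E)-4-(tert-butyldimethylsilyloxy)cinnamate | CC1(C)CC[C@@H](OC(=O)/C=C/c2ccc(O[Si](C)(C)C(C)(C)C)cc2)[C@]2(C)[C@@H](CO[Si](CC)(CC)CC)C(CO[Si](CC)(CC)CC)=CC[C@@H]12 | intermediate
20 | 11,12-dihydroxydrim-7-en-1β-yl (E)-4-(tert-butyldimethylsilyloxy)cinnamate | CC1(C)CC[C@@H](OC(=O)/C=C/c2ccc(O[Si](C)(C)C(C)(C)C)cc2)[C@]2(C)[C@@H](CO)C(CO)=CC[C@@H]12 | intermediate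
21 | 1β-[(E)-4-(tert-butyldimethylsilyloxy)cinnamoyloxy]drim-7-ene-11,12-dial | CC1(C)CC[C@@H](OC(=O)/C=C/c2ccc(O[Si](C)(C)C(C)(C)C)cc2)[C@]2(C)[C@@H](C=O)C(C=O)=CC[C@@H]12 | intermediate
22 | 1β-[(E)-4-hydroxycinnamoyloxy]drim-7-ene-11,12-dial (CNP0187624.1) | CC1(C)CC[C@@H](OC(=O)/C=C/c2ccc(O)cc2)[C@]2(C)[C@@H](C=O)C(C=O)=CC[C@@H]12 | target

**Count**
Total steps: 15. Longest linear sequence: 14 steps (steps 1–10 and 12–15, from 1); step 11 is a one-step side branch.

**Steps most likely to fail**

Step 6. The cycloaddition at the doubly hindered terminus C10 may be slow, so that the temperature it needs erodes facial discrimination by the C1 ester or lets the diene isomerise by 1,5-hydrogen shift. The fallback sets out from 8 and uses a smaller, more reactive haloalkynoate. Cycloaddition with methyl 3-bromopropiolate (toluene, 60–80 °C) should give methyl 8-bromo-1β-(pivaloyloxy)-12-nordrima-5,8-dien-11-oate F1; the other regioisomer would serve equally. Palladium-catalysed methoxycarbonylation of the vinyl bromide (Pd(PPh3)4, CO, MeOH, Et3N, DMF, 70 °C) then installs the second ester carbon and returns to 10.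

Step 7. Under equilibrating amine base the extended enolate may be reprotonated at C5 or on the β-face of C9, or the product may epimerise at C9.

Step 12. Acylation of the hindered C1 hydroxyl (next to the quaternary C10 and close to the C11 silyl ether) may stall, with silyl migration or loss of the mixed anhydride on prolonged heating. The fallback sets out from 14 and builds the cinnamate on the molecule. Acylation with the small diethylphosphonoacetic acid (DCC, DMAP, CH2Cl2) should give 11,12-bis(triethylsilyloxy)drim-7-en-1β-yl (diethoxyphosphoryl)acetate F2. Horner–Wadsworth–Emmons olefination with 4-(tert-butyldimethylsilyloxy)benzaldehyde (LiCl, DBU, MeCN, rt) then forms the (E)-alkene and returns to 19.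

**Further compounds**
F1 | step 6 | methyl 8-bromo-1β-(pivaloyloxy)-12-nordrima-5,8-dien-11-oate | CC1(C)CC[C@@H](OC(=O)C(C)(C)C)[C@]2(C)C(C(=O)OC)=C(Br)CC=C12
F2 | step 12 | 11,12-bis(triethylsilyloxy)drim-7-en-1β-yl (diethoxyphosphoryl)acetate | CC1(C)CC[C@@H](OC(=O)CP(=O)(OCC)OCC)[C@]2(C)[C@@H](CO[Si](CC)(CC)CC)C(CO[Si](CC)(CC)CC)=CC[C@@H]12
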